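**Plan**

- Retrosynthesis: target 12 is traced back through its bis-acetonide 11 (the four phenolic O–H masked as two ketal rings) to the bromine-free bis-ketal ether 8 by cutting all six aryl C–Br bonds at once. Ether 8 is cut at one benzylic C–O bond of the CH2–O–CH2 bridge into alcohol 5 and chloride 6, both from 3,4-dihydroxybenzaldehyde 1.
- Enabling feature: with each ring numbered C1 (benzylic carbon) and C4, C5 (oxygen-bearing), the only C–H carbons are C2 (para to the C5 oxygen), C3 (ortho to the C4 oxygen) and C6 (ortho to the C5 oxygen). All three are oxygen-activated and all three are brominated in the target, so substitution to exhaustion has one possible constitution.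
- Forward order: the two ketal (dioxole) rings are made first (step 1), the aldehyde is reduced (step 2), half is activated as the chloride (step 3) and the two seven-carbon halves are joined at oxygen (step 4). Six bromines then enter in one flask (step 5) and the ketal rings are opened last (step 6). The benzene rings come with 1.
- Stereochemistry: none to control; 12 is achiral, with no stereocentre and no stereogenic double bond.

Key step: step 5

**Route**

Step 1
Reactants: 1 3,4-dihydroxybenzaldehyde; 2 2,2-dimethoxypropane
Product: 4 2,2-dimethyl-1,3-benzodioxole-5-carbaldehyde, via dimethyl acetal 3 (not isolated)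
Conditions: 2 (4 equiv), TsOH·H2O (cat.), PhMe, reflux, MeOH trapped on 4 Å sieves (Soxhlet); then 1 M HCl, THF, 0 °C, brief
Reagents that add atoms: 2,2-dimethoxypropane, COC(C)(C)OC; water, O
Why: Acid-catalysed ketal exchange onto the catechol is driven by trapping of methanol, the formyl group being acetalized on the way by a second equivalent of 2 (which also removes its electron pull from the catechol), and the acyclic dimethyl acetal 3 is then hydrolysed by cold dilute acid far faster than the aryl ketal, so that only the aldehyde is unmasked.

Step 2
Reactants: 4 2,2-dimethyl-1,3-benzodioxole-5-carbaldehyde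
Product: 5 (2,2-dimethyl-1,3-benzodioxol-5-yl)methanol
Conditions: NaBH4, MeOH, 0 °C
Reagents that add atoms: none
Why: Chemoselective NaBH4 reduction of an aromatic aldehyde to the primary benzylic alcohol; the ketal is inert to hydride and to the basic medium, and no stereocentre arises.

Step 3
Reactants: 5 (2,2-dimethyl-1,3-benzodioxol-5-yl)methanol (one half of the batch)
Product: 6 5-(chloromethyl)-2,2-dimethyl-1,3-benzodioxole
Conditions: SOCl2, pyridine, CH2Cl2, 0 °C; cold NaHCO3 wash, used crude
Reagents that add atoms: thionyl chloride, O=S(Cl)Cl
Why: Chlorodehydroxylation through the chlorosulfite (the standard route to piperonyl-type chlorides), with pyridine taking up HCl so that the ketal never meets free acid; the chloride is used at once because the oxygen-rich ring makes it prone to ionize.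

Step 4
Reactants: 5 (2,2-dimethyl-1,3-benzodioxol-5-yl)methanol (other half); 6 5-(chloromethyl)-2,2-dimethyl-1,3-benzodioxole
Product: 8 bis[(2,2-dimethyl-1,3-benzodioxol-5-yl)methyl] ether, via sodium alkoxide 7 (not isolated)
Conditions: NaH, THF–DMF, 0 °C; then 6, 0 °C → rt
Reagents that add atoms: none
Why: Williamson ether synthesis: the primary alkoxide 7 displaces chloride from the unhindered, activated benzylic carbon of 6 by SN2, with no β-hydrogen available for elimination and a ketal that is stable to base.

Step 5
Reactants: 8 bis[(2,2-dimethyl-1,3-benzodioxol-5-yl)methyl] ether; 9 bromine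
Product: 11 bis[(4,6,7-tribromo-2,2-dimethyl-1,3-benzodioxol-5-yl)methyl] ether, via dibromo bis-ketal ether 10 (not isolated)
Conditions: Br2 (2.1 equiv), NaOAc (2.5 equiv), AcOH–CH2Cl2 (1:1), 0 °C, dark; then AgOAc (6.5 equiv), Br2 (4.4 equiv), 0 °C → rt, dark
Reagents that add atoms: bromine, BrBr
Why: Each C–Br bond forms by arenium-ion substitution (attack of electrophilic bromine on the ring, loss of the ring proton to acetate), the classical exhaustive bromination of catechol ethers, run here in two stages in one flask: buffered Br2 first puts one bromine on each ring at C2, para to the C5 oxygen, as piperonyl-type alcohols are known to brominate, giving 10; AgOAc then converts the remaining Br2 into acetyl hypobromite, an electrophile strong enough for the bromine-deactivated carbons C3 and C6 next to the ketal oxygens. The five-membered ketal keeps both oxygen lone pairs in conjugation with the ring even when the neighbouring carbons carry bromine, which two free methoxy groups would not do. No ring is closed and no stereocentre is created. Positional selectivity is not in question because the three carbons attacked are the only C–H carbons of each ring; what the step needs is ring C–H substitution in preference to ipso attack at C1 (which would expel the benzylic ether arm), to oxidation of the benzylic CH2 and to acid cleavage of ketal or ether. This is secured by the ketal masks (no free para-hydroxyl to push the ether out through a quinone methide), by the C2 bromine that enters first and shields C1, by cold, dark, ionic conditions, and by AgOAc, which removes every bromide (that of the first stage included) as AgBr so that AcOH is the only acid present.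

Step 6
Reactants: 11 bis[(4,6,7-tribromo-2,2-dimethyl-1,3-benzodioxol-5-yl)methyl] ether
Product: 12 bis(2,3,6-tribromo-4,5-dihydroxybenzyl) ether
Conditions: CF3CO2H–H2O (9:1), CH2Cl2, 0 °C → rt; evaporation from PhMe; no alcohol in reaction, work-up or chromatography
Reagents that add atoms: none
Why: Acid-catalysed hydrolysis of the two aryl ketals (protonation at a ketal oxygen, opening to the oxocarbenium ion, capture by water, loss of acetone) frees the four phenols, while in strong acid the phenols stay un-ionized and the benzylic carbon sits on a ring carrying three bromines, so ionization of the central ether should be slow and water is the only nucleophile offered.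

**Compound list**

1 | 3,4-dihydroxybenzaldehyde | O=Cc1ccc(O)c(O)c1 | starting material
2 | 2,2-dimethoxypropane | COC(C)(C)OC | starting material
3 | 5-(dimethoxymethyl)-2,2-dimethyl-1,3-benzodioxole (not isolated) | COC(OC)c1ccc2OC(C)(C)Oc2c1 | intermediate
4 | 2,2-dimethyl-1,3-benzodioxole-5-carbaldehyde | CC1(C)Oc2ccc(C=O)cc2O1 | intermediate
5 | (2,2-dimethyl-1,3-benzodioxol-5-yl)methanol | CC1(C)Oc2ccc(CO)cc2O1 | intermediate
6 | 5-(chloromethyl)-2,2-dimethyl-1,3-benzodioxole | CC1(C)Oc2ccc(CCl)cc2O1 | intermediate
7 | sodium (2,2-dimethyl-1,3-benzodioxol-5-yl)methanolate (not isolated) | CC1(C)Oc2ccc(C[O-])cc2O1.[Na+] | intermediate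
8 | bis[(2,2-dimethyl-1,3-benzodioxol-5-yl)methyl] ether | CC1(C)Oc2ccc(COCc3ccc4OC(C)(C)Oc4c3)cc2O1 | intermediate
9 | bromine | BrBr | starting material
10 | bis[(6-bromo-2,2-dimethyl-1,3-benzodioxol-5-yl)methyl] ether (not isolated) | CC1(C)Oc2cc(Br)c(COCc3cc4OC(C)(C)Oc4cc3Br)cc2O1 | intermediate
11 | bis[(4,6,7-tribromo-2,2-dimethyl-1,3-benzodioxol-5-yl)methyl] ether | CC1(C)Oc2c(Br)c(Br)c(COCc3c(Br)c(Br)c4OC(C)(C)Oc4c3Br)c(Br)c2O1 | intermediate
12 | bis(2,3,6-tribromo-4,5-dihydroxybenzyl) ether | Oc1c(O)c(Br)c(COCc2c(Br)c(O)c(O)c(Br)c2Br)c(Br)c1Br | target

**Step count**

Total steps: 6. Longest linear sequence: 6 steps (1 → 4 → 5 → 6 → 8 → 11 → 12; the chloride 6 branches from and rejoins the same line).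

**Steps most likely to fail**

Step 5. The electrophile may attack C1 (para to the C4 oxygen) and expel the alkoxymethyl arm as an oxocarbenium ion. Hydride may be lost from the benzylic CH2. The reaction may stall after two bromines per ring, or a ketal may be lost and the freed catechol over-oxidized. The fallback sets out from 1 and returns at 11: the bromines are introduced before the ether exists, at the aldehyde oxidation level, where the electron-poor formyl carbon cannot leave as a cation and the free phenols drive all three substitutions. Bromine 9 with a catalytic amount of iron powder in warm AcOH should take 1 to 2,3,6-tribromo-4,5-dihydroxybenzaldehyde F1 with loss of HBr. Ketalization of F1 with 2 and TsOH under the conditions of step 1 would pass through 4,6,7-tribromo-5-(dimethoxymethyl)-2,2-dimethyl-1,3-benzodioxole F2 and, after the same cold dilute-acid work-up of F2, give 4,6,7-tribromo-2,2-dimethyl-1,3-benzodioxole-5-carbaldehyde F3 as the isolated aldehyde. NaBH4 in THF–MeOH would reduce F3 to (4,6,7-tribromo-2,2-dimethyl-1,3-benzodioxol-5-yl)methanol F4 without touching the aryl bromides. Half of F4 would be converted with CBr4 and PPh3 into 4,6,7-tribromo-5-(bromomethyl)-2,2-dimethyl-1,3-benzodioxole F5 by an Appel reaction. The other half of F4 would be deprotonated with NaH to sodium (4,6,7-tribromo-2,2-dimethyl-1,3-benzodioxol-5-yl)methanolate F6 in DMF, and F6 would then be alkylated with F5 to give 11, after which step 6 follows unchanged.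

Step 6. The central benzylic ether may solvolyse (exchange of the benzylic oxygen with water or trifluoroacetate) while the ketals are being hydrolysed, or hydrolysis may stall with one ketal left. The fallback sets out from 11 and returns at 12: instead of sparing the ether, solvolysis is driven to completion and the ether is rebuilt under thermodynamic control. Warm 2 M HCl in aqueous dioxane should strip both ketals and hydrolyse the bridge, converging on 2,3,6-tribromo-4,5-dihydroxybenzyl alcohol F7 as the single product. Its ring has no free carbon for C-alkylation, so acid-catalysed dehydration of F7 (cat. TsOH, 1,2-dichloroethane, 4 Å sieves, 50 °C) should end in capture of the benzylic cation by the hydroxymethyl group of a second molecule, giving 12.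

Step 3. The electron-rich benzylic chloride may ionize, leading to Friedel–Crafts self-alkylation or hydrolysis before it meets the alkoxide. The fallback sets out from 4 and returns at 8 by a halide-free reductive etherification. Et3SiH with catalytic BiBr3 in MeCN should hydrosilylate one molecule of 4 to [(2,2-dimethyl-1,3-benzodioxol-5-yl)methoxy]triethylsilane F8 in the flask. The silyl ether F8 condenses there with a second molecule of 4 to an oxocarbenium ion that is reduced by further silane, giving 8 directly and bypassing steps 2 to 4.

**Further compounds**

F1 | step 5 | 2,3,6-tribromo-4,5-dihydroxybenzaldehyde | O=Cc1c(Br)c(Br)c(O)c(O)c1Br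
F2 | step 5 | 4,6,7-tribromo-5-(dimethoxymethyl)-2,2-dimethyl-1,3-benzodioxole | COC(OC)c1c(Br)c(Br)c2OC(C)(C)Oc2c1Br
F3 | step 5 | 4,6,7-tribromo-2,2-dimethyl-1,3-benzodioxole-5-carbaldehyde | CC1(C)Oc2c(Br)c(Br)c(C=O)c(Br)c2O1
F4 | step 5 | (4,6,7-tribromo-2,2-dimethyl-1,3-benzodioxol-5-yl)methanol | CC1(C)Oc2c(Br)c(Br)c(CO)c(Br)c2O1
F5 | step 5 | 4,6,7-tribromo-5-(bromomethyl)-2,2-dimethyl-1,3-benzodioxole | CC1(C)Oc2c(Br)c(Br)c(CBr)c(Br)c2O1
F6 | step 5 | sodium (4,6,7-tribromo-2,2-dimethyl-1,3-benzodioxol-5-yl)methanolate | CC1(C)Oc2c(Br)c(Br)c(C[O-])c(Br)c2O1.[Na+]
F7 | step 6 | 2,3,6-tribromo-4,5-dihydroxybenzyl alcohol | OCc1c(Br)c(Br)c(O)c(O)c1Br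
F8 | step 3 | [(2,2-dimethyl-1,3-benzodioxol-5-yl)methoxy]triethylsilane | CC[Si](CC)(CC)OCc1ccc2OC(C)(C)Oc2c1
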